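**Retrosynthetic overview**

1. The target is reached by fluoride deprotection of an adduct whose C15–C5′ bond comes from a catalytic asymmetric vinylogous Mukaiyama aldol of an (E)-enal (made from a C13 methyl ketone by Horner–Wadsworth–Emmons olefination) with 4-methyl-2-silyloxyfuran; the butenolide ring comes in last.
2. Ring B (C5–C6–C7–C8–C9–C10) is made by one-carbon ring expansion of a trans-hydrindane whose five-membered ring is C5–C6–C8–C9–C10: C7 is added as a cyclopropane CH2 across a C6(OSi)=C8 enol ether, and oxidative opening of the C6–C8 bond under O2 gives the C6 ketone and the C8 tertiary alcohol.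
3. The enabling feature is that ring B carries oxygen at C6 and a methyl-bearing tertiary carbinol at C8, 1,3 across C7 (a β-hydroxy ketone at the C6-ketone level), and that the axial C10 methyl shields the β-face of C8.
4. The hydrindane comes from dehydroabietic acid, used only as the source of ring A (C4, C5, C10 bought): arene degradation to a seco-diacid, Claisen closure of the five-membered ring, Tsuji dehydrogenation, side-chain addition at C9, Babler–Dauben transposition (oxygen to C6) and reductive silylation (sets C9).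
5. Order of ring formation: ring A (chiral pool), five-membered precursor ring, six-membered ring B (key step), butenolide.

Key step: step 10

Numbering: labdane-type numbers of the target are used throughout (decalin C1–C10, 4α-carboxyl carbon C18, chain C11–C15, butenolide atoms 2′–5′ with C5′ on C15); hydrindanes keep these numbers, so their five-membered ring is C5–C6–C8–C9–C10 and C7 is absent until step 9. From 3 onward every intermediate keeps ring A of 2: 4β-CH3, 4α-CO2CH2CH2SiMe3, 5α-H, 10β-CH3.

Assumption: the target is taken to be stable as the open 6α-hydroxy-18-acid and not to close to the 18,6α-lactone under the mildly acidic final work-up.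

**Route**

Step 1
Reactants: 1 dehydroabietic acid
Product: 2 2-(trimethylsilyl)ethyl dehydroabietate
Conditions: Cl3CC(=NH)OCH2CH2SiMe3 (1.5 equiv), toluene, 100 °C
Reagents that add atoms: 2-(trimethylsilyl)ethyl 2,2,2-trichloroacetimidate C[Si](C)(C)CCOC(=N)C(Cl)(Cl)Cl
Why: imidate O-alkylation of the carboxylic acid avoids acyl substitution at the hindered neopentyl carbonyl, marks the C4 carboxyl as different from the two carboxyls made next, and gives an ester that fluoride removes at the end; no stereocentre is touched.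

Step 2
Reactants: 2 2-(trimethylsilyl)ethyl dehydroabietate
Product: 3 ring A seco-diacid (10α-CO2H from old C9; CH2CH2CO2H arm on C5 from C6, old C7 and old C8)
Conditions: RuCl3·xH2O (5 mol %), NaIO4 (excess), CCl4–MeCN–H2O, 25 °C
Reagents that add atoms: sodium periodate [Na+].[O-]I(=O)(=O)=O; water O
Why: oxidative arene degradation by RuO4 made in situ turns the two ring-fusion arene carbons into carboxylic acids and should leave the bought stereocentres C4, C5 and C10 untouched because none carries an activated C–H.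

Step 3
Reactants: 3 ring A seco-diacid
Product: 4 ring A mono-allyl ester (arm CO2CH2CH=CH2; 10α-CO2H free)
Conditions: allyl alcohol (1.1 equiv), EDC·HCl, DMAP (cat.), CH2Cl2, 0 °C
Reagents that add atoms: allyl alcohol C=CCO
Why: Steglich-type carbodiimide esterification should be far faster at the unhindered propanoic acid arm than at the tertiary neopentyl C10 carboxyl, so only the arm is esterified.

Step 4
Reactants: 4 ring A mono-allyl ester
Product: 7 allyl 8-methyl-9-oxo-trans-hydrindane-8-carboxylate (C8 epimers), via acid chloride 5 (not isolated), via allyl β-keto ester 6 (not isolated)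
Conditions: (COCl)2, DMF (cat.), CH2Cl2, 0 → 20 °C; evaporate; LiN(SiMe3)2 (2.2 equiv), THF, −78 → 0 °C; then MeI, 0 → 20 °C
Reagents that add atoms: iodomethane CI
Why: intramolecular Claisen (Dieckmann-type) C-acylation of the allyl ester enolate by the C10 acid chloride closes the five-membered ring (5-exo-trig) trans-fused because both arms are equatorial on ring A, the acid chloride out-competes the C4 ester, and the β-keto ester enolate is C-methylated in the same flask (the C8 configuration is lost in step 5).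

Step 5
Reactants: 7 allyl 8-methyl-9-oxo-trans-hydrindane-8-carboxylate
Product: 8 8-methyl-trans-hydrind-6(8)-en-9-one
Conditions: Pd(OAc)2 (5 mol %), dppe (5 mol %), MeCN, 80 °C
Reagents that add atoms: none
Why: palladium-catalysed decarboxylation–dehydrogenation of an allyl β-keto ester (Tsuji type) proceeds by oxidative addition to zerovalent palladium, loss of CO2 and β-hydride elimination toward the ring CH2, giving the 2-methylcyclopentenone unit without base so that the trans C5–H is kept.

Step 6
Reactants: 8 8-methyl-trans-hydrind-6(8)-en-9-one; 9 2-(2-bromoethyl)-2-methyl-1,3-dioxolane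
Product: 11 9β-hydroxy-8-methyl-9α-[2-(2-methyl-1,3-dioxolan-2-yl)ethyl]-trans-hydrind-6(8)-ene, via Grignard reagent 10 (not isolated)
Conditions: 9, Mg, THF, 40 °C; CeCl3 (anhydrous), THF, −78 °C; then 8, −78 → 0 °C; aq. NH4Cl
Reagents that add atoms: none
Why: organocerium 1,2-addition (Grignard reagent with CeCl3) to the hindered enone carbonyl from the α-face, opposite the angular C10 methyl, suppresses conjugate addition; the C9 configuration is of no consequence because C9 becomes sp2 in step 7.

Step 7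
Reactants: 11 tertiary allylic alcohol
Product: 12 8-methyl-9-[2-(2-methyl-1,3-dioxolan-2-yl)ethyl]-trans-hydrind-8-en-6-one
Conditions: [C5H5NH][CrO3Cl] (pyridinium chlorochromate, 3 equiv), 4 Å molecular sieves, CH2Cl2, 20 °C
Reagents that add atoms: pyridinium chlorochromate c1cc[nH+]cc1.[O-][Cr](=O)(=O)Cl
Why: Babler–Dauben oxidative transposition moves the oxygen from C9 to C6 and the alkene to C8=C9 through a [3,3] shift of the allylic chromate ester and oxidation at C6, and the non-basic medium should leave the now α′ C5–H trans.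

Step 8
Reactants: 12 hydrind-8-en-6-one
Product: 14 8-methyl-6-(trimethylsilyloxy)-9β-[2-(2-methyl-1,3-dioxolan-2-yl)ethyl]-trans-hydrind-6(8)-ene (9α-H), via lithium enolate 13 (not isolated)
Conditions: Li (2.2 equiv), t-BuOH (1.0 equiv), NH3(l)–THF, −78 °C; isoprene; evaporate NH3; Me3SiCl, Et3N, THF, −78 → 0 °C
Reagents that add atoms: chlorotrimethylsilane C[Si](C)(C)Cl
Why: dissolving-metal conjugate reduction with enolate trapping (reductive silylation) gives the C6(O)=C8 enol ether regiospecifically, C9 is protonated on the α-face opposite the C10 methyl so that the side chain ends β (cis to the methyl), and C5 is never enolised.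

Step 9
Reactants: 14 silyl enol ether
Product: 15 6β-(trimethylsilyloxy)-8β-methyl-6α,8α-methano-trans-hydrindane (cyclopropane CH2 = C7)
Conditions: Et2Zn, CH2I2, CH2Cl2, 0 → 20 °C
Reagents that add atoms: diiodomethane ICI
Why: Simmons–Smith cyclopropanation (Furukawa variant) of the electron-rich silyl enol ether, expected from the α-face, brings in C7; the configurations made at C6 and C8 are erased in step 10, and ester and ketal are inert to the zinc carbenoid.

Step 10
Reactants: 15 siloxycyclopropane
Product: 18 8α-hydroxy-8β-methyl-trans-decal-6-one (9β-ketal chain), via cyclopropanol 16 (not isolated), via 8α-hydroperoxide 17 (not isolated)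
Conditions: NH4F (1.5 equiv), MeOH, 0 °C; solvent exchange to toluene; Mn(acac)3 (5 mol %), O2 (1 atm), 20 °C; then PPh3 (1.2 equiv), 0 °C
Reagents that add atoms: dioxygen O=O
Why: After desilylation, trivalent manganese oxidises the cyclopropanol by one electron and the cyclopropyloxy radical undergoes β-scission of the internal C6–C8 bond, which turns the bicyclo[3.1.0]hexane into the cyclohexanone of ring B (C7 inserted between C6 and C8) and leaves a tertiary β-keto radical at C8 that is captured by O2; PPh3 then reduces the hydroperoxide. The closest known types are the manganese-catalysed aerobic ring opening of cyclopropanols to β-peroxy and β-hydroxy ketones and the Saegusa–Ito FeCl3 ring expansion of 1-siloxybicyclo[n.1.0]alkanes. No ring is closed: ring B arises by cleavage of the shared bond of the fused cyclopropane (fragmentative one-carbon ring expansion). The new C8 stereocentre is controlled by the axial C10 methyl, which blocks the axial β-face of the radical in the trans-decalone chair so that O2 should add equatorially from the α-face (8α-O, 8β-CH3); C4, C5, C9 and C10 are untouched and C5 should stay trans because the medium is neutral and the trans-decal-6-one is the stable isomer. The step needs cleavage of the internal rather than the external cyclopropane bond, secured by formation of a tertiary instead of a primary radical and by strain release of the trans-fused bicycle. It also needs O2 capture to outrun hydrogen abstraction, secured by working under 1 atm O2.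

Step 11
Reactants: 18 β-hydroxy ketone
Product: 20 6α,8α-dihydroxy-13-ketone (methyl ketone side chain), via 6α,8α-diol ketal 19 (not isolated)
Conditions: SmI2 (3 equiv), H2O, THF, 0 °C; then 1 M HCl, THF, 20 °C
Reagents that add atoms: water O
Why: single-electron ketyl reduction by samarium diiodide (divalent samarium) should give, like a dissolving-metal reduction, the thermodynamically preferred equatorial 6α-alcohol (a hydride would enter from the open α-face and give the axial 6β-alcohol), and the acidic work-up hydrolyses the dioxolane (acetal hydrolysis).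

Step 12
Reactants: 20 keto diol
Product: 21 6α,8α-bis(triethylsilyloxy)-13-ketone
Conditions: Et3SiOTf (3 equiv), 2,6-lutidine, CH2Cl2, −78 → 0 °C
Reagents that add atoms: triethylsilyl trifluoromethanesulfonate CC[Si](CC)(CC)OS(=O)(=O)C(F)(F)F
Why: silyl triflate silylation protects the secondary 6α-OH (which could otherwise lactonise onto the neighbouring C4 ester under the basic olefination) and the tertiary 8α-OH; any silyl enol ether of the methyl ketone is hydrolysed on work-up.

Step 13
Reactants: 21 bis-silyl ether methyl ketone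
Product: 22 (13E)-N-methoxy-N-methyl enamide
Conditions: (EtO)2P(O)CH2C(O)N(OMe)Me, NaH, THF, 0 → 60 °C
Reagents that add atoms: diethyl [2-(methoxy(methyl)amino)-2-oxoethyl]phosphonate CCOP(=O)(CC(=O)N(C)OC)OCC
Why: Horner–Wadsworth–Emmons olefination of the methyl ketone with a stabilised phosphonate should favour the E-trisubstituted alkene (amide trans to the chain CH2); the minor Z isomer is to be removed by chromatography.

Step 14
Reactants: 22 enamide
Product: 23 (13E)-enal
Conditions: i-Bu2AlH (1.3 equiv), THF, −78 °C; aq. KNaC4H4O6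
Reagents that add atoms: none
Why: Weinreb amide reduction stops at the aldehyde through the stable aluminium chelate, without 1,4-reduction and without touching the hindered neopentyl C4 ester at −78 °C.

Step 15
Reactants: 24 4-methylfuran-2(5H)-one
Product: 25 4-methyl-2-(trimethylsilyloxy)furan
Conditions: Me3SiOTf, Et3N, CH2Cl2, 0 °C
Reagents that add atoms: trimethylsilyl trifluoromethanesulfonate C[Si](C)(C)OS(=O)(=O)C(F)(F)F
Why: soft enolisation and O-silylation of the butenolide gives the 2-silyloxyfuran (a cyclic silyl dienolate) used as the vinylogous nucleophile.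

Step 16
Reactants: 23 (13E)-enal; 25 4-methyl-2-(trimethylsilyloxy)furan
Product: 26 6,8-bis(triethylsilyl) ether 2-(trimethylsilyl)ethyl ester of the target
Conditions: Ti(OiPr)4 (20 mol %), (R)-BINOL (20 mol %), Et2O, −20 °C; then 10 % aq. citric acid
Reagents that add atoms: none
Why: catalytic asymmetric vinylogous Mukaiyama aldol on a tetravalent titanium BINOLate adds furan C5 to the aldehyde; C15 is set by the catalyst (the ligand antipode that gives 15S is to be confirmed on a model enal, the core stereocentres being too remote to matter) and C5′ by the open transition state, which should favour the threo (15S,5′S) adduct.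

Step 17
Reactants: 26 protected target
Product: 27 CNP0292216.1
Conditions: Bu4NF (6 equiv), AcOH (6 equiv), THF–DMF, 0 → 20 °C; pH 4 buffer
Reagents that add atoms: none
Why: fluoride-mediated desilylation cleaves both triethylsilyl ethers and, by attack at silicon with loss of ethene, the 2-(trimethylsilyl)ethyl ester, while the acetic acid buffer should prevent γ-deprotonation of the butenolide (epimerisation at C5′ or elimination of the C15 hydroxyl).

**Compound list**

1 | dehydroabietic acid (abieta-8,11,13-trien-18-oic acid) | CC(C)C1=CC2=C(C=C1)[C@]3(CCC[C@@]([C@@H]3CC2)(C)C(=O)O)C | starting material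
2 | 2-(trimethylsilyl)ethyl dehydroabietate | CC(C)C1=CC2=C(C=C1)[C@]3(CCC[C@@]([C@@H]3CC2)(C)C(=O)OCC[Si](C)(C)C)C | intermediate
3 | ring A seco-diacid (4α-CO2CH2CH2SiMe3, 4β-CH3, 5α-H, 10β-CH3, 10α-CO2H, C5 arm CH2CH2CO2H) | OC(=O)[C@@]1(C)CCC[C@@](C)(C(=O)OCC[Si](C)(C)C)[C@@H]1CCC(=O)O | intermediate
4 | ring A mono-allyl ester (arm CO2CH2CH=CH2, 10α-CO2H free) | OC(=O)[C@@]1(C)CCC[C@@](C)(C(=O)OCC[Si](C)(C)C)[C@@H]1CCC(=O)OCC=C | intermediate
5 | C10 acid chloride of 4 | ClC(=O)[C@@]1(C)CCC[C@@](C)(C(=O)OCC[Si](C)(C)C)[C@@H]1CCC(=O)OCC=C | intermediate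
6 | allyl 9-oxo-trans-hydrindane-8-carboxylate (C8 epimers) | O=C1[C@@]2(C)CCC[C@@](C)(C(=O)OCC[Si](C)(C)C)[C@@H]2CC1C(=O)OCC=C | intermediate
7 | allyl 8-methyl-9-oxo-trans-hydrindane-8-carboxylate (C8 epimers) | O=C1[C@@]2(C)CCC[C@@](C)(C(=O)OCC[Si](C)(C)C)[C@@H]2CC1(C)C(=O)OCC=C | intermediate
8 | 8-methyl-trans-hydrind-6(8)-en-9-one | O=C1[C@@]2(C)CCC[C@@](C)(C(=O)OCC[Si](C)(C)C)[C@@H]2C=C1C | intermediate
9 | 2-(2-bromoethyl)-2-methyl-1,3-dioxolane | CC1(CCBr)OCCO1 | starting material
10 | [2-(2-methyl-1,3-dioxolan-2-yl)ethyl]magnesium bromide | CC1(CC[Mg]Br)OCCO1 | intermediate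
11 | 9β-hydroxy-8-methyl-9α-[2-(2-methyl-1,3-dioxolan-2-yl)ethyl]-trans-hydrind-6(8)-ene | O[C@]1(CCC3(C)OCCO3)[C@@]2(C)CCC[C@@](C)(C(=O)OCC[Si](C)(C)C)[C@@H]2C=C1C | intermediate
12 | 8-methyl-9-[2-(2-methyl-1,3-dioxolan-2-yl)ethyl]-trans-hydrind-8-en-6-one | O=C1C(C)=C(CCC3(C)OCCO3)[C@@]2(C)CCC[C@@](C)(C(=O)OCC[Si](C)(C)C)[C@@H]21 | intermediate
13 | lithium 6(8)-enolate (9α-H, 9β-chain) | [Li]OC1=C(C)[C@H](CCC3(C)OCCO3)[C@@]2(C)CCC[C@@](C)(C(=O)OCC[Si](C)(C)C)[C@@H]21 | intermediate
14 | 8-methyl-6-(trimethylsilyloxy)-9β-[2-(2-methyl-1,3-dioxolan-2-yl)ethyl]-trans-hydrind-6(8)-ene | C[Si](C)(C)OC1=C(C)[C@H](CCC3(C)OCCO3)[C@@]2(C)CCC[C@@](C)(C(=O)OCC[Si](C)(C)C)[C@@H]21 | intermediate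
15 | 6β-(trimethylsilyloxy)-8β-methyl-6α,8α-methano-trans-hydrindane (CH2 = C7) | C[Si](C)(C)O[C@]12C[C@@]1(C)[C@H](CCC4(C)OCCO4)[C@@]3(C)CCC[C@@](C)(C(=O)OCC[Si](C)(C)C)[C@@H]32 | intermediate
16 | 6β-hydroxy-8β-methyl-6α,8α-methano-trans-hydrindane (cyclopropanol) | O[C@]12C[C@@]1(C)[C@H](CCC4(C)OCCO4)[C@@]3(C)CCC[C@@](C)(C(=O)OCC[Si](C)(C)C)[C@@H]32 | intermediate
17 | 8α-hydroperoxy-8β-methyl-trans-decal-6-one (9β-ketal chain) | CC3(CC[C@@H]1[C@@]2(C)CCC[C@@](C)(C(=O)OCC[Si](C)(C)C)[C@@H]2C(=O)C[C@@]1(C)OO)OCCO3 | intermediate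
18 | 8α-hydroxy-8β-methyl-trans-decal-6-one (9β-ketal chain) | CC3(CC[C@@H]1[C@@]2(C)CCC[C@@](C)(C(=O)OCC[Si](C)(C)C)[C@@H]2C(=O)C[C@@]1(C)O)OCCO3 | intermediate
19 | 6α,8α-diol ketal | CC3(CC[C@@H]1[C@@]2(C)CCC[C@@](C)(C(=O)OCC[Si](C)(C)C)[C@@H]2[C@@H](O)C[C@@]1(C)O)OCCO3 | intermediate
20 | 6α,8α-dihydroxy-13-ketone | CC(=O)CC[C@@H]1[C@@]2(C)CCC[C@@](C)(C(=O)OCC[Si](C)(C)C)[C@@H]2[C@@H](O)C[C@@]1(C)O | intermediate
21 | 6α,8α-bis(triethylsilyloxy)-13-ketone | CC(=O)CC[C@@H]1[C@@]2(C)CCC[C@@](C)(C(=O)OCC[Si](C)(C)C)[C@@H]2[C@@H](O[Si](CC)(CC)CC)C[C@@]1(C)O[Si](CC)(CC)CC | intermediate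
22 | (13E)-N-methoxy-N-methyl enamide | CON(C)C(=O)/C=C(\C)CC[C@@H]1[C@@]2(C)CCC[C@@](C)(C(=O)OCC[Si](C)(C)C)[C@@H]2[C@@H](O[Si](CC)(CC)CC)C[C@@]1(C)O[Si](CC)(CC)CC | intermediate
23 | (13E)-enal | O=C/C=C(\C)CC[C@@H]1[C@@]2(C)CCC[C@@](C)(C(=O)OCC[Si](C)(C)C)[C@@H]2[C@@H](O[Si](CC)(CC)CC)C[C@@]1(C)O[Si](CC)(CC)CC | intermediate
24 | 4-methylfuran-2(5H)-one | CC1=CC(=O)OC1 | starting material
25 | 4-methyl-2-(trimethylsilyloxy)furan | Cc1coc(O[Si](C)(C)C)c1 | intermediate
26 | 6,8-bis(triethylsilyl) ether 2-(trimethylsilyl)ethyl ester of the target (15S,5′S) | CC1=CC(=O)O[C@@H]1[C@@H](O)/C=C(\C)CC[C@@H]1[C@@]2(C)CCC[C@@](C)(C(=O)OCC[Si](C)(C)C)[C@@H]2[C@@H](O[Si](CC)(CC)CC)C[C@@]1(C)O[Si](CC)(CC)CC | intermediate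
27 | CNP0292216.1 | CC1=CC(=O)O[C@@H]1[C@@H](O)/C=C(\C)CC[C@@H]1[C@@]2(C)CCC[C@@](C)(C(=O)O)[C@@H]2[C@@H](O)C[C@@]1(C)O | target

**Step count and risks**

Total step count: 17. Longest linear sequence: 16 (steps 1–14, 16, 17).

Steps most likely to fail:

Step 10. What may go wrong: cleavage of the external C6–C7 bond, hydrogen abstraction by the C8 radical before O2 capture, or O2 capture on the β-face. The fallback sets out from 15 and comes back at 18, and makes the C8–O bond by a polar conjugate addition instead of radical capture. FeCl3 in DMF at 0 °C (Saegusa–Ito ring expansion) should give the ring-expanded 8-chloro-8-methyl-trans-decal-6-one F1. NaOAc in MeOH then eliminates HCl to the 8-methyl-trans-decal-7-en-6-one F2. Nucleophilic epoxidation (H2O2, NaOH, MeOH, 0 °C) should enter at C8 from the α-face, opposite the C10 methyl, and give the 7α,8α-epoxy-6-ketone F3. SmI2 (2 equiv) with MeOH in THF at −78 °C cleaves the C7–O bond and gives 18.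

Step 16. What may go wrong: poor enantiofacial discrimination by the catalyst on the β,β-disubstituted enal, or loss of threo selectivity caused by the methyl group next to the reacting furan carbon. The fallback sets out from 23 and comes back at 27, and sets both centres with an auxiliary.
- Evans syn-aldol of 23 with the dibutylboron enolate of (R)-4-benzyl-3-[(4-methoxybenzyloxy)acetyl]oxazolidin-2-one (Bu2BOTf, Et3N, CH2Cl2, −78 °C) should give the syn glycolate adduct F4.
- AlMe3 with MeNHOMe·HCl gives the N-methoxy-N-methylamide F5.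
- Et3SiOTf with 2,6-lutidine gives the C15 triethylsilyl ether F6.
- MeMgBr gives the methyl ketone F7.
- DDQ in CH2Cl2–pH 7 buffer removes the 4-methoxybenzyl group to give the α-hydroxy ketone F8.
- Ph3P=C=C=O (Bestmann ylide) in toluene at 80 °C acylates the hydroxyl and closes the butenolide by intramolecular Wittig olefination to give the C15 silyl ether of 26, F9.
- The fluoride conditions of step 17 then give 27.

Step 8. What may go wrong: reduction of the ester by the dissolved metal, or protonation of C9 from the β-face. The fallback sets out from 12 and comes back at 14. Hydrogenation over palladium on carbon (Pd/C, H2 50 atm, EtOAc) should add both hydrogens from the α-face and give the saturated 8β-methyl-9β-alkyl-trans-hydrindan-6-one F10. Kinetic deprotonation at C8 with LiN(iPr)2 in THF at −78 °C (C5–H is shielded by two quaternary carbons) and trapping with Me3SiCl gives 14.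

**Further compounds**

F1 | step 10 | 8-chloro-8-methyl-trans-decal-6-one (9β-ketal chain, C8 epimers) | CC3(CC[C@@H]1[C@@]2(C)CCC[C@@](C)(C(=O)OCC[Si](C)(C)C)[C@@H]2C(=O)CC1(C)Cl)OCCO3
F2 | step 10 | 8-methyl-trans-decal-7-en-6-one (9β-ketal chain) | CC3(CC[C@@H]1[C@@]2(C)CCC[C@@](C)(C(=O)OCC[Si](C)(C)C)[C@@H]2C(=O)C=C1C)OCCO3
F3 | step 10 | 7α,8α-epoxy-8β-methyl-trans-decal-6-one (9β-ketal chain) | CC3(CC[C@@H]1[C@@]2(C)CCC[C@@](C)(C(=O)OCC[Si](C)(C)C)[C@@H]2C(=O)[C@H]4O[C@@]14C)OCCO3
F4 | step 16 | syn glycolate aldol adduct with (R)-4-benzyloxazolidinone auxiliary | COc7ccc(CO[C@@H](C(=O)N5[C@H](Cc6ccccc6)COC5=O)[C@@H](O)/C=C(\C)CC[C@@H]1[C@@]2(C)CCC[C@@](C)(C(=O)OCC[Si](C)(C)C)[C@@H]2[C@@H](O[Si](CC)(CC)CC)C[C@@]1(C)O[Si](CC)(CC)CC)cc7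
F5 | step 16 | N-methoxy-N-methylamide of the glycolate adduct | COc7ccc(CO[C@@H](C(=O)N(C)OC)[C@@H](O)/C=C(\C)CC[C@@H]1[C@@]2(C)CCC[C@@](C)(C(=O)OCC[Si](C)(C)C)[C@@H]2[C@@H](O[Si](CC)(CC)CC)C[C@@]1(C)O[Si](CC)(CC)CC)cc7
F6 | step 16 | C15 triethylsilyl ether of the amide | COc7ccc(CO[C@@H](C(=O)N(C)OC)[C@@H](O[Si](CC)(CC)CC)/C=C(\C)CC[C@@H]1[C@@]2(C)CCC[C@@](C)(C(=O)OCC[Si](C)(C)C)[C@@H]2[C@@H](O[Si](CC)(CC)CC)C[C@@]1(C)O[Si](CC)(CC)CC)cc7
F7 | step 16 | α-(4-methoxybenzyloxy) methyl ketone | COc7ccc(CO[C@@H](C(C)=O)[C@@H](O[Si](CC)(CC)CC)/C=C(\C)CC[C@@H]1[C@@]2(C)CCC[C@@](C)(C(=O)OCC[Si](C)(C)C)[C@@H]2[C@@H](O[Si](CC)(CC)CC)C[C@@]1(C)O[Si](CC)(CC)CC)cc7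
F8 | step 16 | α-hydroxy methyl ketone | O[C@@H](C(C)=O)[C@@H](O[Si](CC)(CC)CC)/C=C(\C)CC[C@@H]1[C@@]2(C)CCC[C@@](C)(C(=O)OCC[Si](C)(C)C)[C@@H]2[C@@H](O[Si](CC)(CC)CC)C[C@@]1(C)O[Si](CC)(CC)CC
F9 | step 16 | C15 triethylsilyl ether of 26 | CC1=CC(=O)O[C@@H]1[C@@H](O[Si](CC)(CC)CC)/C=C(\C)CC[C@@H]1[C@@]2(C)CCC[C@@](C)(C(=O)OCC[Si](C)(C)C)[C@@H]2[C@@H](O[Si](CC)(CC)CC)C[C@@]1(C)O[Si](CC)(CC)CC
F10 | step 8 | 8β-methyl-9β-[2-(2-methyl-1,3-dioxolan-2-yl)ethyl]-trans-hydrindan-6-one | O=C1[C@H](C)[C@H](CCC3(C)OCCO3)[C@@]2(C)CCC[C@@](C)(C(=O)OCC[Si](C)(C)C)[C@@H]21
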